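Everything rests on the C6–C7 bond, which belongs both to the butenolide (O, C12, C11, C7, C6) and to the ten-membered carbocycle (C1–C10). An acyclic (Z)-enol triflate at C7, cis to the C12 ester, carries a C6 aldehyde flanked by a C4–C5 epoxide; one Nozaki–Hiyama–Kishi reaction closes the carbocycle and, through lactonization of the C6 alkoxide, the butenolide. The epoxide is a latent C5=C6 alkene and C4–O bridge: once the C1 ketone is unmasked, base opens it by vinylogous elimination and the C4 alkoxide closes the hemiketal. C8 and C10 derive from a glutamic-acid lactone, C4 from a Sharpless epoxidation.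

Key step: step 19

Remark: locants are germacrane locants of the target (C1 hemiketal carbon, C4 and C10 methyl-bearing, C6–O–C12 lactone, C13 acetoxymethyl); the C1 hemiketal is assumed to form under thermodynamic control, its configuration being fixed by C4 through the cis oxygen bridge.

Abbreviations: TES = triethylsilyl, TBS = tert-butyldimethylsilyl, PMB = 4-methoxybenzyl, Tf = trifluoromethylsulfonyl, R* = (E)-4-(TBSO)-2-methylbut-2-enoyl.

Step 1
Reactants: 1 (S)-5-(hydroxymethyl)dihydrofuran-2(3H)-one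
Product: 2 (S)-5-[(TESO)methyl]dihydrofuran-2(3H)-one
Conditions: Et3SiCl, imidazole, CH2Cl2, 0 °C to rt
Reagents that add atoms: chlorotriethylsilane, CC[Si](Cl)(CC)CC
Why: Imidazole-mediated silylation of the primary alcohol should give a silyl ether that survives the enolate and organolithium steps and can later be oxidized directly.

Step 2
Reactants: 2 (S)-5-[(TESO)methyl]dihydrofuran-2(3H)-one
Product: 3 (3R,5S)-3-methyl-5-[(TESO)methyl]dihydrofuran-2(3H)-one
Conditions: LiN(iPr)2, THF, −78 °C; MeI, −78 °C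
Reagents that add atoms: iodomethane, CI
Why: Enolate alkylation of a γ-substituted butyrolactone should take place on the face opposite the silyloxymethyl group, giving mainly the trans lactone and so setting C10 (R) from the chiral-pool C8 (S) centre.

Step 3
Reactants: 3 (3R,5S)-3-methyl-5-[(TESO)methyl]dihydrofuran-2(3H)-one; 4 4-bromo-2-methylbut-1-ene
Product: 6 (6R,8S)-8-hydroxy-2,6-dimethyl-9-(TESO)non-1-en-5-one, via (3-methylbut-3-en-1-yl)lithium 5 (not isolated)
Conditions: 4, t-BuLi (2 equiv), Et2O, −78 °C; then 3, −78 °C; AcOH quench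
Reagents that add atoms: none
Why: Bromine–lithium exchange gives a primary alkyllithium that should add only once to the lactone carbonyl at −78 °C, because the lithium hemiketal alkoxide persists until the quench (organolithium mono-addition to a lactone).

Step 4
Reactants: 7 (tert-butyldimethylsilyloxy)acetaldehyde; 8 ethyl 2-(triphenylphosphoranylidene)propanoate
Product: 9 ethyl (E)-4-(TBSO)-2-methylbut-2-enoate
Conditions: CH2Cl2, rt
Reagents that add atoms: none
Why: Wittig olefination with the stabilized α-branched ylide should give the (E)-trisubstituted enoate.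

Step 5
Reactants: 9 ethyl (E)-4-(TBSO)-2-methylbut-2-enoate
Product: 10 (E)-4-(TBSO)-2-methylbut-2-enoic acid
Conditions: LiOH, THF–H2O, 0 °C to rt; then aq. HCl to pH 4, 0 °C
Reagents that add atoms: lithium hydroxide, [Li+].[OH-]
Why: Saponification of the ethyl ester should leave the primary silyl ether and the alkene geometry intact.

Step 6
Reactants: 6 (6R,8S)-8-hydroxy-2,6-dimethyl-9-(TESO)non-1-en-5-one; 10 (E)-4-(TBSO)-2-methylbut-2-enoic acid
Product: 11 (2S,4R)-4,8-dimethyl-5-oxo-1-(TESO)non-8-en-2-yl (E)-4-(TBSO)-2-methylbut-2-enoate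
Conditions: DCC, DMAP (cat.), CH2Cl2, 0 °C to rt
Reagents that add atoms: none
Why: Steglich esterification should acylate the only free hydroxyl, at C8, with retention of configuration.

Step 7
Reactants: 11 (2S,4R)-4,8-dimethyl-5-oxo-1-(TESO)non-8-en-2-yl (E)-4-(TBSO)-2-methylbut-2-enoate
Product: 12 (2S,4R)-4,8-dimethyl-1,5-dioxonon-8-en-2-yl (E)-4-(TBSO)-2-methylbut-2-enoate
Conditions: (COCl)2, DMSO, CH2Cl2, −78 to −30 °C; Et3N, −78 to 0 °C
Reagents that add atoms: none
Why: Under Swern conditions the primary triethylsilyl ether should be cleaved and oxidized to the C7 aldehyde in one flask, while the primary TBS ether is not touched.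

Step 8
Reactants: 13 4-methoxybenzyl alcohol; 14 methyl acrylate
Product: 15 methyl 3-(PMBO)propanoate
Conditions: PMe3 (10 mol %), THF, rt
Reagents that add atoms: none
Why: Phosphine-catalysed oxa-Michael addition of the benzylic alcohol to the acrylate should give the β-alkoxy ester.

Step 9
Reactants: 12 (2S,4R)-4,8-dimethyl-1,5-dioxonon-8-en-2-yl (E)-4-(TBSO)-2-methylbut-2-enoate; 15 methyl 3-(PMBO)propanoate
Product: 16 methyl (4S,6R)-3-hydroxy-2-[(PMBO)methyl]-6,10-dimethyl-7-oxo-4-(R*-oxy)undec-10-enoate (mixture at C2 and C3)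
Conditions: 15, LiN(iPr)2, THF, −78 °C; then 12, −78 °C; AcOH quench
Reagents that add atoms: none
Why: Aldol addition of the ester enolate should occur at the aldehyde much faster than at the hindered C1 ketone, and the two new stereocentres are erased in steps 10 and 11, so they need no control.

Step 10
Reactants: 16 methyl (4S,6R)-3-hydroxy-2-[(PMBO)methyl]-6,10-dimethyl-7-oxo-4-(R*-oxy)undec-10-enoate
Product: 17 methyl (4S,6R)-2-[(PMBO)methyl]-6,10-dimethyl-3,7-dioxo-4-(R*-oxy)undec-10-enoate (mixture at C2)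
Conditions: Dess–Martin periodinane, NaHCO3, CH2Cl2, rt
Reagents that add atoms: none
Why: Dess–Martin oxidation should give the β-keto ester under neutral conditions that do not eliminate the β-alkoxy group.

Step 11
Reactants: 17 methyl (4S,6R)-2-[(PMBO)methyl]-6,10-dimethyl-3,7-dioxo-4-(R*-oxy)undec-10-enoate
Product: 18 methyl (2Z,4S,6R)-2-[(PMBO)methyl]-6,10-dimethyl-7-oxo-4-(R*-oxy)-3-(TfO)undeca-2,10-dienoate
Conditions: LiN(SiMe3)2, THF, −78 °C; Comins' reagent, −78 to 0 °C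
Reagents that add atoms: N-(5-chloropyridin-2-yl)-1,1,1-trifluoro-N-[(trifluoromethyl)sulfonyl]methanesulfonamide (Comins' reagent), Clc1ccc(nc1)N(S(=O)(=O)C(F)(F)F)S(=O)(=O)C(F)(F)F
Why: The lithium enolate of the β-keto ester is a six-membered chelate, so O-sulfonylation (enol triflate formation) should place the triflate cis to the ester, the geometry that later lets C6 reach C12; a minor (E)-isomer would be removed by chromatography.

Step 12
Reactants: 18 methyl (2Z,4S,6R)-2-[(PMBO)methyl]-6,10-dimethyl-7-oxo-4-(R*-oxy)-3-(TfO)undeca-2,10-dienoate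
Product: 19 methyl (2Z,4S,6R)-2-(hydroxymethyl)-6,10-dimethyl-7-oxo-4-(R*-oxy)-3-(TfO)undeca-2,10-dienoate
Conditions: DDQ, CH2Cl2–pH 7 buffer, 0 °C
Reagents that add atoms: none
Why: Oxidative cleavage of the 4-methoxybenzyl ether by DDQ should spare the silyl ether, the esters, the triflate and the 1,1-disubstituted alkene.

Step 13
Reactants: 19 methyl (2Z,4S,6R)-2-(hydroxymethyl)-6,10-dimethyl-7-oxo-4-(R*-oxy)-3-(TfO)undeca-2,10-dienoate
Product: 20 methyl (2Z,4S,6R)-2-(acetoxymethyl)-6,10-dimethyl-7-oxo-4-(R*-oxy)-3-(TfO)undeca-2,10-dienoate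
Conditions: Ac2O, pyridine, DMAP (cat.), CH2Cl2, 0 °C
Reagents that add atoms: acetic anhydride, CC(=O)OC(C)=O
Why: Acetylation of the primary allylic alcohol installs the C13 acetate of the target.

Step 14
Reactants: 20 methyl (2Z,4S,6R)-2-(acetoxymethyl)-6,10-dimethyl-7-oxo-4-(R*-oxy)-3-(TfO)undeca-2,10-dienoate
Product: 21 methyl (2Z,4S,6R)-2-(acetoxymethyl)-7,7-dimethoxy-6,10-dimethyl-4-(R*-oxy)-3-(TfO)undeca-2,10-dienoate
Conditions: MeOSiMe3, Me3SiOTf (5 mol %), CH2Cl2, −78 to −40 °C; pyridine quench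
Reagents that add atoms: methoxytrimethylsilane, CO[Si](C)(C)C
Why: Silyl triflate-catalysed ketalization at low temperature should mask C1 without enolization at C10, so that the alkenylmetal of step 19 cannot add to a ketone five atoms away.

Step 15
Reactants: 21 methyl (2Z,4S,6R)-2-(acetoxymethyl)-7,7-dimethoxy-6,10-dimethyl-4-(R*-oxy)-3-(TfO)undeca-2,10-dienoate
Product: 22 methyl (2Z,4S,6R,10E)-2-(acetoxymethyl)-7,7-dimethoxy-6,10-dimethyl-12-oxo-4-(R*-oxy)-3-(TfO)dodeca-2,10-dienoate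
Conditions: (E)-but-2-enal (10 equiv), second-generation Hoveyda–Grubbs catalyst (10 mol %), CH2Cl2, 40 °C
Reagents that add atoms: (E)-but-2-enal, C/C=C/C=O
Why: Olefin cross-metathesis of the 1,1-disubstituted alkene with an enal should give the trisubstituted (E)-enal under thermodynamic control, the electron-poor tri- and tetrasubstituted alkenes being inert.

Step 16
Reactants: 22 methyl (2Z,4S,6R,10E)-2-(acetoxymethyl)-7,7-dimethoxy-6,10-dimethyl-12-oxo-4-(R*-oxy)-3-(TfO)dodeca-2,10-dienoate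
Product: 23 methyl (2Z,4S,6R,10E)-2-(acetoxymethyl)-12-hydroxy-7,7-dimethoxy-6,10-dimethyl-4-(R*-oxy)-3-(TfO)dodeca-2,10-dienoate
Conditions: NaBH4, CeCl3·7H2O, MeOH, −40 °C
Reagents that add atoms: none
Why: Luche reduction should reduce the aldehyde 1,2-selectively to the (E)-allylic alcohol without touching the esters or the triflate.

Step 17
Reactants: 23 methyl (2Z,4S,6R,10E)-2-(acetoxymethyl)-12-hydroxy-7,7-dimethoxy-6,10-dimethyl-4-(R*-oxy)-3-(TfO)dodeca-2,10-dienoate
Product: 24 methyl (2Z,4S,6R,10S,11S)-2-(acetoxymethyl)-10,11-epoxy-12-hydroxy-7,7-dimethoxy-6,10-dimethyl-4-(R*-oxy)-3-(TfO)dodec-2-enoate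
Conditions: Ti(OiPr)4, L-(+)-diethyl tartrate, t-BuOOH, 4 Å molecular sieves, CH2Cl2, −20 °C
Reagents that add atoms: tert-butyl hydroperoxide, CC(C)(C)OO
Why: Sharpless asymmetric epoxidation with L-(+)-diethyl tartrate should deliver oxygen to the face of the (E)-allylic alcohol that gives the (4S,5S)-epoxide in target locants (the sense known for geraniol), fixing the C4–O stereocentre by reagent control.

Step 18
Reactants: 24 methyl (2Z,4S,6R,10S,11S)-2-(acetoxymethyl)-10,11-epoxy-12-hydroxy-7,7-dimethoxy-6,10-dimethyl-4-(R*-oxy)-3-(TfO)dodec-2-enoate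
Product: 25 methyl (2Z,4S,6R,10S,11R)-2-(acetoxymethyl)-10,11-epoxy-7,7-dimethoxy-6,10-dimethyl-12-oxo-4-(R*-oxy)-3-(TfO)dodec-2-enoate
Conditions: Dess–Martin periodinane, NaHCO3, CH2Cl2, 0 °C to rt
Reagents that add atoms: none
Why: Dess–Martin oxidation should convert the epoxy alcohol into the α,β-epoxy aldehyde without epimerization or epoxide opening.

Step 19
Reactants: 25 methyl (2Z,4S,6R,10S,11R)-2-(acetoxymethyl)-10,11-epoxy-7,7-dimethoxy-6,10-dimethyl-12-oxo-4-(R*-oxy)-3-(TfO)dodec-2-enoate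
Product: 27 (4S,5S,8S,10R)-13-acetoxy-4,5-epoxy-1,1-dimethoxy-8-(R*-oxy)germacr-7(11)-en-12,6-olide (C6 epimers), via macrocyclic hydroxy ester 26 (not isolated)
Conditions: CrCl2 (10 equiv), NiCl2 (2 mol %), DMF–THF, 25 °C, slow addition of 25 to 0.002 M
Reagents that add atoms: none
Why: Zerovalent nickel (from NiCl2 and CrCl2) inserts into the C7–OTf bond, the alkenyl group passes to trivalent chromium and adds to the C6 aldehyde, and the C6 alkoxide then attacks the cis C12 methyl ester and expels methoxide. The closest known reaction type is the Nozaki–Hiyama–Kishi macrocyclization of an alkenyl triflate onto an aldehyde, joined to the butenolide annulation known for (Z)-β-sulfonyloxy and β-iodo enoates. The ten-membered carbocycle C1–C10 closes by intramolecular 1,2-addition at the C6 carbonyl (10-exo), and the butenolide (O, C12, C11, C7, C6) closes by 5-exo-trig acyl substitution, possible only because the (Z)-triflate holds C6 cis to C12. The new stereocentre C6 should form under Felkin-type control by the C5 epoxide carbon but needs no control, since both epimers lose it in step 21. The step needs aldehyde over ketone selectivity (secured by the C1 ketal), ring closure over oligomerization (high dilution; the trans-epoxide and the tetrasubstituted alkene stiffen the chain) and addition over β-elimination of the C8 acyloxy group (allylic 1,3-strain with the C13 acetoxymethyl group keeps the C8–O bond out of the C7–Cr plane).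

Step 20
Reactants: 27 (4S,5S,8S,10R)-13-acetoxy-4,5-epoxy-1,1-dimethoxy-8-(R*-oxy)germacr-7(11)-en-12,6-olide
Product: 28 (4S,5S,8S,10R)-13-acetoxy-4,5-epoxy-1-oxo-8-(R*-oxy)germacr-7(11)-en-12,6-olide
Conditions: PPTS (0.2 equiv), acetone–H2O (10:1), 25 °C
Reagents that add atoms: water, O
Why: Mild acid hydrolysis of the acyclic dimethyl ketal should be far faster than opening of the trisubstituted epoxide or cleavage of the TBS ether.

Step 21
Reactants: 28 (4S,5S,8S,10R)-13-acetoxy-4,5-epoxy-1-oxo-8-(R*-oxy)germacr-7(11)-en-12,6-olide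
Product: 30 (1R,4S,5E,8S,10R)-13-acetoxy-1,4-epoxy-1-hydroxy-8-(R*-oxy)germacra-5,7(11)-dien-12,6-olide, via ring-opened hydroxy ketone 29 (not isolated)
Conditions: DBU (1.2 equiv), CH2Cl2, 0 to 25 °C
Reagents that add atoms: none
Why: DBU removes the γ-hydrogen at C6, the 2-oxidofuran opens the epoxide at C5 (vinylogous E1cB) and the C4 alkoxide adds to the C1 ketone across the ring (the glaucolide-to-hirsutinolide isomerization), so C4 keeps its configuration, C1 is set thermodynamically as the cis-bridged hemiketal and the bridge enforces the cis ring geometry of C5=C6.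

Step 22
Reactants: 30 (1R,4S,5E,8S,10R)-13-acetoxy-1,4-epoxy-1-hydroxy-8-(R*-oxy)germacra-5,7(11)-dien-12,6-olide
Product: 31 (1R,4S,5E,8S,10R)-13-acetoxy-1,4-epoxy-1-hydroxy-8-[(E)-4-hydroxy-2-methylbut-2-enoyloxy]germacra-5,7(11)-dien-12,6-olide (target CNP0154520.2)
Conditions: HF·pyridine, pyridine, THF, 0 to 25 °C
Reagents that add atoms: none
Why: Buffered fluoride desilylation should cleave the primary TBS ether and leave the acetate, the enol lactone and the hemiketal untouched.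

Compound list
1 | (S)-5-(hydroxymethyl)dihydrofuran-2(3H)-one | O=C1CC[C@@H](CO)O1 | starting material
2 | (S)-5-[(TESO)methyl]dihydrofuran-2(3H)-one | O=C1CC[C@@H](CO[Si](CC)(CC)CC)O1 | intermediate
3 | (3R,5S)-3-methyl-5-[(TESO)methyl]dihydrofuran-2(3H)-one | O=C1[C@H](C)C[C@@H](CO[Si](CC)(CC)CC)O1 | intermediate
4 | 4-bromo-2-methylbut-1-ene | C=C(C)CCBr | starting material
5 | (3-methylbut-3-en-1-yl)lithium | [Li]CCC(C)=C | intermediate
6 | (6R,8S)-8-hydroxy-2,6-dimethyl-9-(TESO)non-1-en-5-one | C=C(C)CCC(=O)[C@H](C)C[C@H](O)CO[Si](CC)(CC)CC | intermediate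
7 | (tert-butyldimethylsilyloxy)acetaldehyde | O=CCO[Si](C)(C)C(C)(C)C | starting material
8 | ethyl 2-(triphenylphosphoranylidene)propanoate | CCOC(=O)C(C)=P(c1ccccc1)(c1ccccc1)c1ccccc1 | starting material
9 | ethyl (E)-4-(TBSO)-2-methylbut-2-enoate | CCOC(=O)/C(C)=C/CO[Si](C)(C)C(C)(C)C | intermediate
10 | (E)-4-(TBSO)-2-methylbut-2-enoic acid | OC(=O)/C(C)=C/CO[Si](C)(C)C(C)(C)C | intermediate
11 | (2S,4R)-4,8-dimethyl-5-oxo-1-(TESO)non-8-en-2-yl (E)-4-(TBSO)-2-methylbut-2-enoate | C=C(C)CCC(=O)[C@H](C)C[C@H](OC(=O)/C(C)=C/CO[Si](C)(C)C(C)(C)C)CO[Si](CC)(CC)CC | intermediate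
12 | (2S,4R)-4,8-dimethyl-1,5-dioxonon-8-en-2-yl (E)-4-(TBSO)-2-methylbut-2-enoate | C=C(C)CCC(=O)[C@H](C)C[C@H](OC(=O)/C(C)=C/CO[Si](C)(C)C(C)(C)C)C=O | intermediate
13 | 4-methoxybenzyl alcohol | COc1ccc(CO)cc1 | starting material
14 | methyl acrylate | C=CC(=O)OC | starting material
15 | methyl 3-(PMBO)propanoate | COC(=O)CCOCc1ccc(OC)cc1 | intermediate
16 | methyl (4S,6R)-3-hydroxy-2-[(PMBO)methyl]-6,10-dimethyl-7-oxo-4-(R*-oxy)undec-10-enoate | C=C(C)CCC(=O)[C@H](C)C[C@H](OC(=O)/C(C)=C/CO[Si](C)(C)C(C)(C)C)C(O)C(COCc1ccc(OC)cc1)C(=O)OC | intermediate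
17 | methyl (4S,6R)-2-[(PMBO)methyl]-6,10-dimethyl-3,7-dioxo-4-(R*-oxy)undec-10-enoate | C=C(C)CCC(=O)[C@H](C)C[C@H](OC(=O)/C(C)=C/CO[Si](C)(C)C(C)(C)C)C(=O)C(COCc1ccc(OC)cc1)C(=O)OC | intermediate
18 | methyl (2Z,4S,6R)-2-[(PMBO)methyl]-6,10-dimethyl-7-oxo-4-(R*-oxy)-3-(TfO)undeca-2,10-dienoate | C=C(C)CCC(=O)[C@H](C)C[C@H](OC(=O)/C(C)=C/CO[Si](C)(C)C(C)(C)C)/C(OS(=O)(=O)C(F)(F)F)=C(\COCc1ccc(OC)cc1)C(=O)OC | intermediate
19 | methyl (2Z,4S,6R)-2-(hydroxymethyl)-6,10-dimethyl-7-oxo-4-(R*-oxy)-3-(TfO)undeca-2,10-dienoate | C=C(C)CCC(=O)[C@H](C)C[C@H](OC(=O)/C(C)=C/CO[Si](C)(C)C(C)(C)C)/C(OS(=O)(=O)C(F)(F)F)=C(\CO)C(=O)OC | intermediate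
20 | methyl (2Z,4S,6R)-2-(acetoxymethyl)-6,10-dimethyl-7-oxo-4-(R*-oxy)-3-(TfO)undeca-2,10-dienoate | C=C(C)CCC(=O)[C@H](C)C[C@H](OC(=O)/C(C)=C/CO[Si](C)(C)C(C)(C)C)/C(OS(=O)(=O)C(F)(F)F)=C(\COC(C)=O)C(=O)OC | intermediate
21 | methyl (2Z,4S,6R)-2-(acetoxymethyl)-7,7-dimethoxy-6,10-dimethyl-4-(R*-oxy)-3-(TfO)undeca-2,10-dienoate | C=C(C)CCC(OC)(OC)[C@H](C)C[C@H](OC(=O)/C(C)=C/CO[Si](C)(C)C(C)(C)C)/C(OS(=O)(=O)C(F)(F)F)=C(\COC(C)=O)C(=O)OC | intermediate
22 | methyl (2Z,4S,6R,10E)-2-(acetoxymethyl)-7,7-dimethoxy-6,10-dimethyl-12-oxo-4-(R*-oxy)-3-(TfO)dodeca-2,10-dienoate | O=C/C=C(\C)CCC(OC)(OC)[C@H](C)C[C@H](OC(=O)/C(C)=C/CO[Si](C)(C)C(C)(C)C)/C(OS(=O)(=O)C(F)(F)F)=C(\COC(C)=O)C(=O)OC | intermediate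
23 | methyl (2Z,4S,6R,10E)-2-(acetoxymethyl)-12-hydroxy-7,7-dimethoxy-6,10-dimethyl-4-(R*-oxy)-3-(TfO)dodeca-2,10-dienoate | OC/C=C(\C)CCC(OC)(OC)[C@H](C)C[C@H](OC(=O)/C(C)=C/CO[Si](C)(C)C(C)(C)C)/C(OS(=O)(=O)C(F)(F)F)=C(\COC(C)=O)C(=O)OC | intermediate
24 | methyl (2Z,4S,6R,10S,11S)-2-(acetoxymethyl)-10,11-epoxy-12-hydroxy-7,7-dimethoxy-6,10-dimethyl-4-(R*-oxy)-3-(TfO)dodec-2-enoate | OC[C@@H]1O[C@@]1(C)CCC(OC)(OC)[C@H](C)C[C@H](OC(=O)/C(C)=C/CO[Si](C)(C)C(C)(C)C)/C(OS(=O)(=O)C(F)(F)F)=C(\COC(C)=O)C(=O)OC | intermediate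
25 | methyl (2Z,4S,6R,10S,11R)-2-(acetoxymethyl)-10,11-epoxy-7,7-dimethoxy-6,10-dimethyl-12-oxo-4-(R*-oxy)-3-(TfO)dodec-2-enoate | O=C[C@@H]1O[C@@]1(C)CCC(OC)(OC)[C@H](C)C[C@H](OC(=O)/C(C)=C/CO[Si](C)(C)C(C)(C)C)/C(OS(=O)(=O)C(F)(F)F)=C(\COC(C)=O)C(=O)OC | intermediate
26 | macrocyclic hydroxy ester: ten-membered carbocycle with C6–OH, exocyclic C7=C11 bearing the C12 methyl ester cis to C6 and the C13 acetate, (4S,5S)-epoxide, C1 dimethyl ketal, C8 O-R* (C6 epimers) | OC1[C@@H]2O[C@@]2(C)CCC(OC)(OC)[C@H](C)C[C@H](OC(=O)/C(C)=C/CO[Si](C)(C)C(C)(C)C)/C1=C(\COC(C)=O)C(=O)OC | intermediate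
27 | (4S,5S,8S,10R)-13-acetoxy-4,5-epoxy-1,1-dimethoxy-8-(R*-oxy)germacr-7(11)-en-12,6-olide (C6 epimers) | CC(=O)OCC1=C2C([C@@H]3O[C@@]3(C)CCC(OC)(OC)[C@H](C)C[C@@H]2OC(=O)/C(C)=C/CO[Si](C)(C)C(C)(C)C)OC1=O | intermediate
28 | (4S,5S,8S,10R)-13-acetoxy-4,5-epoxy-1-oxo-8-(R*-oxy)germacr-7(11)-en-12,6-olide (C6 epimers) | CC(=O)OCC1=C2C([C@@H]3O[C@@]3(C)CCC(=O)[C@H](C)C[C@@H]2OC(=O)/C(C)=C/CO[Si](C)(C)C(C)(C)C)OC1=O | intermediate
29 | (4S,5E,8S,10R)-13-acetoxy-4-hydroxy-1-oxo-8-(R*-oxy)germacra-5,7(11)-dien-12,6-olide | CC(=O)OCC1=C2/C(=C\[C@@](C)(O)CCC(=O)[C@H](C)C[C@@H]2OC(=O)/C(C)=C/CO[Si](C)(C)C(C)(C)C)OC1=O | intermediate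
30 | (1R,4S,5E,8S,10R)-13-acetoxy-1,4-epoxy-1-hydroxy-8-(R*-oxy)germacra-5,7(11)-dien-12,6-olide | CC(=O)OCC1=C2/C(=C\[C@]3(C)CC[C@@](O)(O3)[C@H](C)C[C@@H]2OC(=O)/C(C)=C/CO[Si](C)(C)C(C)(C)C)OC1=O | intermediate
31 | (1R,4S,5E,8S,10R)-13-acetoxy-1,4-epoxy-1-hydroxy-8-[(E)-4-hydroxy-2-methylbut-2-enoyloxy]germacra-5,7(11)-dien-12,6-olide (CNP0154520.2) | CC(=O)OCC1=C2/C(=C\[C@]3(C)CC[C@@](O)(O3)[C@H](C)C[C@@H]2OC(=O)/C(C)=C/CO)OC1=O | target

Total step count: 22. Longest linear sequence: 19 steps (steps 1, 2, 3, 6, 7 and 9–22).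

Steps most likely to fail

Step 19. The slow ten-membered closure may lose to intermolecular coupling, the alkenylmetal may eliminate the C8 acyloxy group to an allene, or CrCl2 may reductively open the epoxy aldehyde. The fallback closes the same C6–C7 bond by an intramolecular Stille acylation, which involves no carbanionic alkenylmetal. It sets out from 25. Oxidation with NaClO2 (NaH2PO4, 2-methylbut-2-ene, t-BuOH–H2O) should give epoxy acid F1. Me3SnSnMe3, Pd(PPh3)4 and LiCl in THF should then convert the triflate into alkenylstannane F2. 1-Chloro-N,N,2-trimethylprop-1-en-1-amine should give acid chloride F3, which is not isolated but cyclized at high dilution with Pd2(dba)3 and tri(2-furyl)phosphine to macrocyclic keto ester F4. Luche reduction (NaBH4, CeCl3·7H2O) of the C6 ketone and spontaneous lactonization bring the route back at 27.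

Step 21. The 2-oxidofuran may expel the C13 acetate instead of opening the epoxide, and DBU may epimerize C10 next to the C1 ketone. The fallback replaces the base-induced elimination by epoxide opening and selenoxide elimination. It sets out from 28. PhSeNa (from PhSeH and NaH, THF) should open the epoxide at the less substituted C5, and the freed C4 hydroxyl should close the hemiketal to give hydroxy selenide F5. Oxidation with H2O2 and syn-elimination of the selenoxide, which can only involve H6 because C4 is quaternary, should return the route at 30.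

Step 20. The acid may open the tertiary epoxide, assisted by the liberated C1 carbonyl, before the base step can use it. The fallback inverts the order. It sets out from 27. DBU should open the epoxide first and give tertiary alcohol F6 with the ketal intact. PPTS in wet acetone then unmasks C1, which should be trapped at once by the C4 hydroxyl as the hemiketal, returning the route at 30.

Further compounds
F1 | step 19 | epoxy acid (C6 carboxylic acid corresponding to 25) | OC(=O)[C@@H]1O[C@@]1(C)CCC(OC)(OC)[C@H](C)C[C@H](OC(=O)/C(C)=C/CO[Si](C)(C)C(C)(C)C)/C(OS(=O)(=O)C(F)(F)F)=C(\COC(C)=O)C(=O)OC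
F2 | step 19 | alkenylstannane (C7 trimethylstannyl analogue of F1) | OC(=O)[C@@H]1O[C@@]1(C)CCC(OC)(OC)[C@H](C)C[C@H](OC(=O)/C(C)=C/CO[Si](C)(C)C(C)(C)C)/C([Sn](C)(C)C)=C(\COC(C)=O)C(=O)OC
F3 | step 19 | acid chloride of F2 | ClC(=O)[C@@H]1O[C@@]1(C)CCC(OC)(OC)[C@H](C)C[C@H](OC(=O)/C(C)=C/CO[Si](C)(C)C(C)(C)C)/C([Sn](C)(C)C)=C(\COC(C)=O)C(=O)OC
F4 | step 19 | macrocyclic keto ester (C6 ketone analogue of 26) | O=C1[C@@H]2O[C@@]2(C)CCC(OC)(OC)[C@H](C)C[C@H](OC(=O)/C(C)=C/CO[Si](C)(C)C(C)(C)C)/C1=C(\COC(C)=O)C(=O)OC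
F5 | step 21 | hydroxy selenide (C5 phenylselanyl, C1–O–C4 hemiketal, C5 and C6 epimers) | CC(=O)OCC1=C2C(OC1=O)C([Se]c4ccccc4)[C@]3(C)CC[C@@](O)(O3)[C@H](C)C[C@@H]2OC(=O)/C(C)=C/CO[Si](C)(C)C(C)(C)C
F6 | step 20 | tertiary alcohol (C4–OH, C5=C6 ylidene butenolide, C1 dimethyl ketal) | CC(=O)OCC1=C2/C(=C\[C@@](C)(O)CCC(OC)(OC)[C@H](C)C[C@@H]2OC(=O)/C(C)=C/CO[Si](C)(C)C(C)(C)C)OC1=O
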